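Either birch or oak goes on next, and the charge is chosen for the longer chains at 15 h.

common to all: G 2 mol%; L 0.26 mM

| charge | E | remark | time |
|---|---|---|---|
| west | 0.053 M | run made earlier |  |
| north | 0.094 M | run made earlier |  |
| south | 0.18 M | run made earlier |  |
| birch | 0.050 M |  | 15 h |
| oak | 0.15 M |  | 15 h |

| run | time / h | Z / % | E / % |
|---|---|---|---|
| west | 1.33 | 10.8 | 91.0 |
| west | 2.50 | 24.9 | 73.1 |
| west | 4.00 | 41.7 | 58.4 |
| west | 8.00 | 69.8 | 26.6 |
| west | 15.0 | 91.4 | 7.8 |
| north | 1.33 | 29.9 | 71.6 |
| north | 2.50 | 57.7 | 43.7 |
| north | 4.00 | 77.9 | 21.1 |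
| north | 8.00 | 96.1 | 4.2 |
| north | 15.0 | 99.6 | 0.5 |
| south | 3.00 | 95.0 | 6.4 |
| south | 6.00 | 98.6 | 0 |
| south | 10.0 | 101.0 | 0 |
| south | 12.0 | 100.1 | 0 |
| south | 15.0 | 99.2 | 0 |

(standard deviation of a reading: 1 percentage point)

- the average divides the monomer in chains by the number of chains begun, living and dead together
- steps that have been proposed: E + Q -> Z + Q; E + G -> Q + Z; G -> J; G + L -> X
- the earlier runs do not show the number of chains; that part of a forecast is a guess

* which of the two ends with the longer chains by the average number of monomer units in a chain (chains begun, living or dead) ("neither" if they lie within 10%) (birch / oak / neither)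
* average number of monomer units in a chain (chains begun, living or dead) at the end, birch
* average number of monomer units in a chain (chains begun, living or dead) at the end, oak

The earlier runs do not show how many chains begin, so a yardstick has to stand in for that count. If L removes its own amount of G, birch holds 0.740 mM of G beyond the charge of L, and its E divided by half of that gives 135. This is the even-split length: the chain length with E fully in chains, while half of the G beyond L's charge begins chains and the other half becomes J. Oak, with 2.74 mM, comes to 109, so birch starts longer than oak on this scale.

But birch may not finish. West, at nearly the same E, read Z 91.4% at 15.0 h, and that share brings birch down to 124, still 1.14 times oak, beyond the margin of 10%.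

The slopes lean the same way. Past the lag, the logarithm of E falls at 0.179 h⁻¹ in west and 0.426 h⁻¹ in north, a reading of 2.38 times, while G beyond L's charge rises 2.02 times. More of that G seems to begin chains in north than in west, and oak, like north, holds more E than birch, so this reckoning charges birch.

The forecast also says birch, but lower than this reckoning: 88 (58 to 125) for birch and 63 (50 to 82) for oak. Its words: “Chain counts are inferred, so I shade birch down to 88.”

    E + Q → Z + Q, rate k1*[Q]*[E] (k = 9.20 L mol⁻¹ min⁻¹)
    E + G → Q + Z (k = 0.130 L mol⁻¹ min⁻¹)
    G → J (k = 0.00910 min⁻¹)
    G + L → X (k = 9700 L mol⁻¹ min⁻¹)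

The flask gives birch, with 154 for birch and 92.4 for oak, each above the forecast's high end. Birch stands above its even-split length of 135, with Q at 2.91 × 10⁻⁴ M against J at 4.49 × 10⁻⁴ M. Oak stands below its 109, with Q at 0.00162 M against J at 0.00112 M. A neighbour of birch charged with 0.085 M of E holds 1.44 mM of G beyond L's charge, so its even-split length is 118. That neighbour ends with Z at 99.6%, Q at 7.18 × 10⁻⁴ M, J at 7.22 × 10⁻⁴ M and a chain length of 118.

The runs stem from a simulated flask for an exercise, and the scatter is random.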